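## Analysis of the target

Tetraphlorethol C (18, C24H18O12) is a linear chain of four benzene rings, A to D, joined by three diaryl ether oxygens. It carries nine free phenolic hydroxyls and has no stereocentre. Ring A is the 3,5-dihydroxyphenoxy end and is the only ring with three oxygens (C1, C3, C5), with hydrogen on C2, C4 and C6. Rings B, C and D are each 1,2,4,6-tetraoxygenated. Every ether oxygen joins an unhindered carbon of one ring (C1 of ring A, C4 of ring B, C4 of ring C) to a C1 of the next ring that is flanked by two ortho oxygens. The free nonaphenol is polar and air-sensitive, because rings B and C are hydroquinone-type 1,4-dioxygenated rings, so the oxygens must stay alkylated until the last step. The difficulty is therefore not stereochemical: four nearly identical rings can be told apart only by the order of assembly, and each ether bond has a hindered, di-ortho-substituted oxygen on one side. The route rests on ring A: its 1,3,5-trioxygenated pattern with three ring hydrogens is what a 3-alkoxy vinylketene and a terminal ynol ether give on benzannulation. The flanked C1 oxygen of ring B can therefore enter as the oxygen of an alkyne, and ring A can be built around it instead of being coupled to it.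

## Retrosynthetic reasoning

**18 to 17.** Only O–alkyl bonds are cut: seven O–methyl bonds on rings B, C and D and one O–ethyl bond on ring A. The three diaryl ether bonds are C(sp2)–O on both sides and survive a Lewis-acid dealkylation. All oxidation-prone phenols are thus released in one final operation. Forward, the step must cleave eight ethers completely without degrading the product.

**17 to 11 and 12.** In ring A of 17 (C1 bears the oxygen to ring B, C3 the free hydroxyl, C5 the ethoxy group) the bonds C1–C6 and C2–C3 are cut. The C1–C2 unit with its aryloxy oxygen becomes the alkyne of ynol ether 11. The four carbons C3, C4, C5 and C6 are the ring of cyclobutenone 12 (its carbonyl carbon, CH2, ethoxy carbon and vinylic CH). The cut is made here because ring A is the only ring with the simple 1,3,5 pattern. It also removes the third coupling onto a flanked phenol, which would otherwise be needed on the largest and most valuable intermediate. Forward, the benzannulation must join the unsubstituted alkyne carbon to the ketene carbonyl carbon, so that the aryloxy group ends meta to the new hydroxyl.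

**11 to 8 to 7.** The O–C(sp) bond is traced back to phenol 7 through the dichlorovinyl ether 8. The phenoxide adds to a small, linear chloroalkyne formed in the flask, and an alkyllithium then eliminates and exchanges the two chlorines. The electrophile is rod-shaped, so the two ortho methoxy groups of ring B do not block it. Forward, the sequence must deliver a terminal ynol ether and handle it without acid.

**7 to 6 to 5 and 2.** The ether between rings B and C is cut at the O–C4(ring B) bond, on the unhindered side. The electrophile is then bromide 2, whose C–Br carbon has two ortho hydrogens, and the nucleophile is the flanked phenol 5. A hindered phenoxide is tolerated better in copper-catalysed coupling than a di-ortho-substituted aryl halide. The benzyl ether of 6 masks the next flanked hydroxyl and is removed by hydrogenolysis.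

**5 to 4 to 3 and 2.** The ether between rings C and D is cut the same way, at O–C4(ring C), giving phenol 3 (ring D with all four oxygens in place) and the same bromide 2. One building block thus serves for rings B and C.

**2 to 1.** The benzyl ether is cut back to bromophenol 1. It is needed so that the bromophenol cannot couple with itself.

## Alternatives that were turned down

**Alternative 1:** The three diaryl ether bonds would be made by fluoride displacement on aryl fluorides activated by two ortho formyl groups. The formyl groups would afterwards be converted into the six hydroxyls at C2 and C6 of rings B, C and D. The forward key step is the sixfold Dakin-type (Baeyer–Villiger) oxidation of hexa-aldehyde A1 with a peracid to hexaformate A2, followed by formate hydrolysis and cleavage of three methyl ethers.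
- For it: the ether bonds at the flanked carbons are formed by an electronically driven substitution at the activated carbon, not by a coupling at a hindered oxygen. On that point it is stronger than the copper couplings used here, and it needs no metal.
- Against it: in A1 each formyl group has only an ortho aryloxy donor and no para donor, and each ring carries two electron-withdrawing formyl groups. Aryl migration is therefore not strongly favoured over hydride migration to the carboxylic acid, and six such events must all go the right way in one molecule. Formate loss would also expose hydroquinone-type rings to the oxidant.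
- Comparison: the dealkylation at the end is not saved. The chosen route keeps every oxygen at its final oxidation level from the start and places its single selectivity question in one pericyclic cascade.

**Alternative 2:** Ring D would be built from an open chain by cutting its C4–C5 bond. The forward key step is the alkoxide-mediated Claisen cyclisation of the symmetrical diketo diester A3 to the methyl 3-aryloxy-2,4,6-trihydroxybenzoate A4.
- For it: the route is biomimetic, the symmetry of A3 removes any regiochemical question, and the flanked oxygen of ring D is attached at an sp3 carbon.
- Against it: A3 contains an α-aryloxy 1,3-diketone, which alkoxide can cleave by retro-Claisen reaction. Chains of this type also close through oxygen to pyranones. A4 carries an extra carbomethoxy group, so hydrolysis and decarboxylation are added, and the six methyl ethers still need cleavage. The rings A–B–C phenol needed for A3 requires the same couplings onto flanked oxygens as the chosen route.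
- Comparison: the sequence is longer. Both routes build a terminal ring from scratch, but the chosen cascade delivers ring A with no surplus carbon and under neutral thermal conditions.

**Alternative 3:** Ring C would be built in the middle by cutting its C1–C2 bond. The forward key step opens pyrone A5 with a magnesium alkoxide and recloses it by Claisen condensation of the aryloxymethyl ketone carbon onto the ester. The product is A6, the heptamethyl ether with both ring C hydroxyls free.
- For it: this is the most convergent plan. The rings A–B half and phenol 3 are joined through the pyrone by two easy substitutions, and only one coupling at a flanked phenol remains against two in the chosen route. On convergence it is clearly stronger.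
- Against it: after ring opening, the carbanion needed sits on a carbon activated by a single ketone. The more acidic methylene between the ketone and the enol ether cannot give a six-membered ring. Reclosure through oxygen back to a pyrone competes. The 4-aryloxy group of A5 is a vinylogous aryl ester, which the alkoxide can displace with loss of ring D.
- Comparison: the chosen route is linear and longer in couplings, but its ring-forming step has one orientation, set by the polarity of ketene and ynol ether, and no competing mode of closure.

Key step: step 8

Assumption: cyclobutenone 12 and phenol 3 are used as purchased (12 stored cold), and the ring A hydroxyl left free by the benzannulation is carried unprotected into the final dealkylation.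

## Route

**Step 1**
Reactants: 1 4-bromo-2,6-dimethoxyphenol
Product: 2 2-(benzyloxy)-5-bromo-1,3-dimethoxybenzene
Conditions: BnBr, K2CO3, DMF, 25–50 °C
Reagents that add atoms: benzyl bromide, BrCc1ccccc1
Why: Williamson ether synthesis; the flanked phenol is deprotonated by K2CO3 and the primary benzylic electrophile is not impeded by the ortho methoxy groups. The benzyl ether prevents self-coupling of the bromophenol and is later removed without touching methyl or diaryl ethers.

**Step 2**
Reactants: 2 2-(benzyloxy)-5-bromo-1,3-dimethoxybenzene; 3 2,4,6-trimethoxyphenol
Product: 4 2-(benzyloxy)-1,3-dimethoxy-5-(2,4,6-trimethoxyphenoxy)benzene (rings C–D benzyl ether)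
Conditions: CuI (cat.), picolinic acid (cat.), K3PO4, DMSO, 90–100 °C, degassed, Ar
Reagents that add atoms: none
Why: Ullmann diaryl ether synthesis with a picolinate ligand, a system suited to di-ortho-substituted phenols; the C–Br carbon of 2 has two ortho hydrogens. Exclusion of air protects the electron-rich phenoxide of 3 from oxidation.

**Step 3**
Reactants: 4 rings C–D benzyl ether
Product: 5 2,6-dimethoxy-4-(2,4,6-trimethoxyphenoxy)phenol (rings C–D phenol)
Conditions: H2 (1 atm), 10% Pd/C, EtOAc–MeOH, 25 °C
Reagents that add atoms: none
Why: Hydrogenolysis of a benzyl aryl ether; methyl ethers and the diaryl ether are inert and no halogen is left in the molecule.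

**Step 4**
Reactants: 5 rings C–D phenol; 2 2-(benzyloxy)-5-bromo-1,3-dimethoxybenzene
Product: 6 2-(benzyloxy)-5-[2,6-dimethoxy-4-(2,4,6-trimethoxyphenoxy)phenoxy]-1,3-dimethoxybenzene (rings B–C–D benzyl ether)
Conditions: CuI (cat.), picolinic acid (cat.), K3PO4, DMSO, 90–100 °C, degassed, Ar
Reagents that add atoms: none
Why: Second Ullmann diaryl ether synthesis with the same bromide; the nucleophilic oxygen of 5 has the same two ortho methoxy groups as that of 3, and the remote ring D adds no hindrance at the reacting centre.

**Step 5**
Reactants: 6 rings B–C–D benzyl ether
Product: 7 4-[2,6-dimethoxy-4-(2,4,6-trimethoxyphenoxy)phenoxy]-2,6-dimethoxyphenol (rings B–C–D phenol)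
Conditions: H2 (1 atm), 10% Pd/C, EtOAc–MeOH, 25 °C
Reagents that add atoms: none
Why: Hydrogenolysis of the benzyl ether frees the flanked C1 hydroxyl of ring B; all other ethers are stable.

**Step 6**
Reactants: 7 rings B–C–D phenol
Product: 8 (E)-1,2-dichlorovinyl ether of phenol 7
Conditions: Cl2C=CHCl, K2CO3, DMF, 70 °C
Reagents that add atoms: trichloroethylene, ClC=C(Cl)Cl
Why: Base-mediated dichlorovinylation of a phenol; the base dehydrochlorinates trichloroethylene in the flask and the phenoxide adds anti to the resulting chloroalkyne, giving the E enol ether. The linear two-carbon electrophile reaches the oxygen despite the two ortho methoxy groups.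

**Step 7**
Reactants: 8 (E)-1,2-dichlorovinyl ether of phenol 7
Product: 11 ethynyl ether of phenol 7 (rings B–C–D aryl ynol ether), via chloroethynyl ether 9 (not isolated), via lithium aryloxyacetylide 10 (not isolated)
Conditions: n-BuLi (2.2 equiv), THF, −78 to −40 °C; then H2O, −78 °C; quick filtration through Et3N-deactivated silica, stored cold
Reagents that add atoms: none
Why: Dichlorovinyl ether route to ynol ethers; the first equivalent of n-BuLi removes the vinylic hydrogen and chloride to give 9, the second exchanges the remaining chlorine for lithium to give 10, and protonation gives 11. The low temperature keeps the alkyllithium from metalating the methoxyarene rings, and the non-acidic work-up avoids hydration of the ynol ether.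

**Step 8**
Reactants: 11 ethynyl ether of phenol 7; 12 3-ethoxycyclobut-2-en-1-one
Product: 17 3-ethoxy-5-aryloxyphenol (ring A monoethyl heptamethyl ether of tetraphlorethol C bearing one free ring A hydroxyl), via ethoxyvinylketene 13 (not isolated), via vinylcyclobutenone 14 (not isolated), via dienylketene 15 (not isolated), via cyclohexadienone 16 (not isolated)
Conditions: 11 in toluene, 110 °C (sealed, Ar), slow addition of 12 (2–3 equiv); then K2CO3, MeOH, 25 °C
Reagents that add atoms: none
Why: Danheiser benzannulation, the thermal reaction of a cyclobutenone with an oxygen-substituted alkyne, applied here to an aryl ynol ether. Heating opens 12 by 4π electrocyclic ring opening to vinylketene 13, whose electrophilic central ketene carbon is attacked by the nucleophilic terminal carbon of 11; the [2+2] cycloaddition across the ketene C=C gives 14, with the aryloxy carbon bonded to the former α-carbon of the ketene. A second, reversible 4π opening gives dienylketene 15, and the isomer with the ketene and ethoxyvinyl arms cis closes ring A by thermal disrotatory 6π electrocyclisation (ketene carbon to vinyl CH2) to 16, which tautomerises irreversibly to phenol 17. The only selectivity needed is the orientation of the [2+2] step; the oxygen lone pair of 11 makes the unsubstituted alkyne carbon the nucleophile, so the aryloxy group ends meta to the new hydroxyl and, with the ethoxy group from C3 of 12, the 1,3,5 pattern of ring A results. No stereocentre survives, since the sp3 carbon of 14 is lost on ring opening. The aryl ynol ether has no β-hydrogen on its oxygen substituent, so the retro-ene loss of ketene that limits alkyl ynol ethers at this temperature is not available. Slow addition of 12 keeps the concentration of 13 low against ketene dimerisation, and the carbonate methanolysis returns any 17 that was acylated by 13.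

**Step 9**
Reactants: 17 ring A monoethyl heptamethyl ether of tetraphlorethol C
Product: 18 tetraphlorethol C
Conditions: BBr3 (excess), CH2Cl2, −78 to 25 °C; then degassed ice-water, EtOAc extraction under Ar; Sephadex LH-20
Reagents that add atoms: none
Why: Lewis-acid ether cleavage; BBr3 coordinates each ether oxygen and bromide attacks the methyl or ethyl carbon, while the diaryl ether C(sp2)–O bonds are not cleaved. Excess reagent and warming serve the slower ethyl ether, and the oxygen-free work-up protects the hydroquinone-type rings B and C.

## Compound list

1 | 4-bromo-2,6-dimethoxyphenol | COc1cc(Br)cc(OC)c1O | starting material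
2 | 2-(benzyloxy)-5-bromo-1,3-dimethoxybenzene | COc1cc(Br)cc(OC)c1OCc1ccccc1 | intermediate
3 | 2,4,6-trimethoxyphenol | COc1cc(OC)c(O)c(OC)c1 | starting material
4 | 2-(benzyloxy)-1,3-dimethoxy-5-(2,4,6-trimethoxyphenoxy)benzene (rings C–D benzyl ether) | COc1cc(Oc2c(OC)cc(OC)cc2OC)cc(OC)c1OCc1ccccc1 | intermediate
5 | 2,6-dimethoxy-4-(2,4,6-trimethoxyphenoxy)phenol (rings C–D phenol) | Oc1c(OC)cc(Oc2c(OC)cc(OC)cc2OC)cc1OC | intermediate
6 | 2-(benzyloxy)-5-[2,6-dimethoxy-4-(2,4,6-trimethoxyphenoxy)phenoxy]-1,3-dimethoxybenzene (rings B–C–D benzyl ether) | COc1cc(Oc2c(OC)cc(Oc3c(OC)cc(OC)cc3OC)cc2OC)cc(OC)c1OCc1ccccc1 | intermediate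
7 | 4-[2,6-dimethoxy-4-(2,4,6-trimethoxyphenoxy)phenoxy]-2,6-dimethoxyphenol (rings B–C–D phenol) | Oc1c(OC)cc(Oc2c(OC)cc(Oc3c(OC)cc(OC)cc3OC)cc2OC)cc1OC | intermediate
8 | (E)-1,2-dichlorovinyl ether of phenol 7 | Cl/C=C(/Cl)Oc1c(OC)cc(Oc2c(OC)cc(Oc3c(OC)cc(OC)cc3OC)cc2OC)cc1OC | intermediate
9 | chloroethynyl ether of phenol 7 | ClC#COc1c(OC)cc(Oc2c(OC)cc(Oc3c(OC)cc(OC)cc3OC)cc2OC)cc1OC | intermediate
10 | lithium aryloxyacetylide of phenol 7 | [Li]C#COc1c(OC)cc(Oc2c(OC)cc(Oc3c(OC)cc(OC)cc3OC)cc2OC)cc1OC | intermediate
11 | ethynyl ether of phenol 7 (rings B–C–D aryl ynol ether) | C#COc1c(OC)cc(Oc2c(OC)cc(Oc3c(OC)cc(OC)cc3OC)cc2OC)cc1OC | intermediate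
12 | 3-ethoxycyclobut-2-en-1-one | CCOC1=CC(=O)C1 | starting material
13 | 3-ethoxybuta-1,3-dien-1-one (ethoxyvinylketene) | C=C(OCC)C=C=O | intermediate
14 | 3-aryloxy-4-(1-ethoxyvinyl)cyclobut-2-en-1-one, racemic (aryl = rings B–C–D of 7) | C=C(OCC)C1C(=O)C=C1Oc1c(OC)cc(Oc2c(OC)cc(Oc3c(OC)cc(OC)cc3OC)cc2OC)cc1OC | intermediate
15 | 3-aryloxy-5-ethoxyhexa-1,3,5-trien-1-one, ketene and ethoxyvinyl arms cis (dienylketene) | O=C=C/C(Oc1c(OC)cc(Oc2c(OC)cc(Oc3c(OC)cc(OC)cc3OC)cc2OC)cc1OC)=C\C(OCC)=C | intermediate
16 | 3-aryloxy-5-ethoxycyclohexa-2,4-dien-1-one | O=C1C=C(Oc2c(OC)cc(Oc3c(OC)cc(Oc4c(OC)cc(OC)cc4OC)cc3OC)cc2OC)C=C(OCC)C1 | intermediate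
17 | 3-ethoxy-5-aryloxyphenol (ring A monoethyl, heptamethyl ether of tetraphlorethol C, one ring A hydroxyl free) | CCOc1cc(O)cc(Oc2c(OC)cc(Oc3c(OC)cc(Oc4c(OC)cc(OC)cc4OC)cc3OC)cc2OC)c1 | intermediate
18 | tetraphlorethol C | Oc1cc(O)cc(Oc2c(O)cc(Oc3c(O)cc(Oc4c(O)cc(O)cc4O)cc3O)cc2O)c1 | target

## Step count and risks

Total step count: 9. Longest linear sequence: 9 steps, from 1 to 18; compounds 3 and 12 are purchased and 2 is used twice.

**Step 8 (key step).** The vinylogous ester character of 12 should raise the barrier of its first ring opening. At the temperature then required, ketene dimerisation, capture of 13 by the product phenol, and slow uptake of the ketene by the less nucleophilic aryl ynol ether may take over. The cascade may also stall before the second ring opening. Fallback: ring A is bought instead of built. Starting from phenol 7, an Ullmann coupling with 1-bromo-3,5-dimethoxybenzene under the conditions of step 4 should give the nonamethyl ether of tetraphlorethol C F1. Treatment with BBr3 as in step 9 then returns to the route at target 18.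

**Step 7.** The terminal aryl ynol ether may be lost by hydration or oligomerisation during work-up and concentration, and excess alkyllithium may metalate a methoxyarene ring. Fallback: the alkyne is capped. Starting from 8, acetylide 10 is quenched with Me3SiCl in place of water to give the trimethylsilyl ynol ether F2, which should survive chromatography and storage. Heating F2 with 12 as in step 8 should give the 2-trimethylsilyl phenol F3, with silicon between the hydroxyl and the aryloxy group. Ipso-protodesilylation of this very electron-rich ring with CF3CO2H in CH2Cl2 returns to the route at 17.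

**Step 4 (and, less so, step 2).** The coupling of a di-ortho-methoxy phenoxide with an electron-rich bromide may be slow, so that oxidative degradation of the phenoxide by copper and traces of air, or reduction of the bromide, overtakes it. Fallback: the aryl partner is changed from halide to boron. Starting from 2, bromine–lithium exchange and borylation (n-BuLi, then B(OiPr)3, then dilute acid) give [4-(benzyloxy)-3,5-dimethoxyphenyl]boronic acid F4. A Chan–Lam coupling of F4 with phenol 5 (Cu(OAc)2, pyridine, 4 Å molecular sieves, CH2Cl2, 25 °C, dry air) returns to the route at 6. The same coupling of F4 with 3 would return at 4.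

**Step 9.** Dealkylation may stop short at one or more of the eight ether sites, the ethyl ether being the slowest, and the free nonaphenol may degrade by air oxidation during isolation. Fallback: the product is isolated as a derivative. Starting from 17, the crude product of the BBr3 treatment is acetylated (Ac2O, pyridine) to the nonaacetate of tetraphlorethol C F5, which can be purified on silica and separated from incompletely dealkylated material for recycling. Deacetylation with catalytic NaOMe in degassed MeOH, followed by an acidic resin, returns to the route at 18.

## Further compounds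

F1 | step 8 | nonamethyl ether of tetraphlorethol C | COc1cc(OC)cc(Oc2c(OC)cc(Oc3c(OC)cc(Oc4c(OC)cc(OC)cc4OC)cc3OC)cc2OC)c1
F2 | step 7 | trimethylsilylethynyl ether of phenol 7 | C[Si](C)(C)C#COc1c(OC)cc(Oc2c(OC)cc(Oc3c(OC)cc(OC)cc3OC)cc2OC)cc1OC
F3 | step 7 | 3-aryloxy-5-ethoxy-2-(trimethylsilyl)phenol (aryl = rings B–C–D of 7) | CCOc1cc(O)c([Si](C)(C)C)c(Oc2c(OC)cc(Oc3c(OC)cc(Oc4c(OC)cc(OC)cc4OC)cc3OC)cc2OC)c1
F4 | step 4 | [4-(benzyloxy)-3,5-dimethoxyphenyl]boronic acid | COc1cc(B(O)O)cc(OC)c1OCc1ccccc1
F5 | step 9 | nonaacetate of tetraphlorethol C | CC(=O)Oc1cc(OC(C)=O)cc(Oc2c(OC(C)=O)cc(Oc3c(OC(C)=O)cc(Oc4c(OC(C)=O)cc(OC(C)=O)cc4OC(C)=O)cc3OC(C)=O)cc2OC(C)=O)c1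
A1 | alternative 1 | hexa-aldehyde: rings B, C and D each with formyl groups at C2 and C6, ring A dimethyl ether, ring D C4 methyl ether | COc1cc(OC)cc(Oc2c(C=O)cc(Oc3c(C=O)cc(Oc4c(C=O)cc(OC)cc4C=O)cc3C=O)cc2C=O)c1
A2 | alternative 1 | hexaformate of the ring A dimethyl, ring D C4 methyl ether of tetraphlorethol C | COc1cc(OC)cc(Oc2c(OC=O)cc(Oc3c(OC=O)cc(Oc4c(OC=O)cc(OC)cc4OC=O)cc3OC=O)cc2OC=O)c1
A3 | alternative 2 | dimethyl 4-aryloxy-3,5-dioxoheptanedioate (aryl = hexamethoxy rings A–B–C) | COC(=O)CC(=O)C(Oc1cc(OC)c(Oc2cc(OC)c(Oc3cc(OC)cc(OC)c3)c(OC)c2)c(OC)c1)C(=O)CC(=O)OC
A4 | alternative 2 | methyl 3-aryloxy-2,4,6-trihydroxybenzoate (ring D with a carbomethoxy group at C5) | COC(=O)c1c(O)cc(O)c(Oc2cc(OC)c(Oc3cc(OC)c(Oc4cc(OC)cc(OC)c4)c(OC)c3)c(OC)c2)c1O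
A5 | alternative 3 | 4-(2,4,6-trimethoxyphenoxy)-6-(aryloxymethyl)-2H-pyran-2-one (aryl = tetramethoxy rings A–B) | O=C1C=C(Oc2c(OC)cc(OC)cc2OC)C=C(COc2cc(OC)c(Oc3cc(OC)cc(OC)c3)c(OC)c2)O1
A6 | alternative 3 | heptamethyl ether of tetraphlorethol C with the two ring C hydroxyls free | COc1cc(OC)cc(Oc2c(OC)cc(Oc3c(O)cc(Oc4c(OC)cc(OC)cc4OC)cc3O)cc2OC)c1
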